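**Retrosynthetic overview**

1. Locants follow the dihydrochalcone name (ring A = C1'–C6', ring B = phenyl, ring C = pyran O1''/C4''–C6''). The target comes from its 4'-O-silyl ether by fluoride; that ether comes from the ring C annulation.
2. Key disconnection: ring C is cut across C4''–C5'' and O1''–C6'' into a ring A salicylaldehyde and isobutene. Forward, one chiral Brønsted acid-catalysed Prins-type oxa-[4+2] annulation makes both bonds, the ring and the only stereocentre (4''R).
3. Enabling feature: the carbinol carbon C4'' and the ether oxygen O1'' sit on adjacent ring A carbons (C5', C6'). So O1''–C6'=C5'–C4''(H)=O is a salicylaldehyde (a latent protonated ortho-quinone methide), and C5''H2–C6''Me2 is isobutene, whose gem-dimethyl carbon carries the cation to oxygen.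
4. The aldehyde comes from formylation of the single free ring A carbon (C5'), after selective 4'-O-silylation (blocks the wrong ortho-hydroxyl; the 2'-OH stays chelated to the ketone), after Friedel–Crafts acylation of 2,4,6-trihydroxytoluene with 3-phenylpropanoic acid.
5. Ring order: rings A and B are bought; ring C is the only ring formed (step 4).

Key step: step 4

Remark: the stereocentre as drawn is 4''R (OH > C5' > C5''H2 > H); the bicyclic compounds are named with chroman numbering (C4 = C4'', C3 = C5'', C2 = C6''); 2,4,6-trihydroxytoluene is taken as commercial.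

**Step 1**
Reactants: 1 2,4,6-trihydroxytoluene (2-methylbenzene-1,3,5-triol); 2 3-phenylpropanoic acid
Product: 3 1-(2,4,6-trihydroxy-3-methylphenyl)-3-phenylpropan-1-one (2',4',6'-trihydroxy-3'-methyldihydrochalcone)
Conditions: BF3·OEt2 (neat, as medium), 85 °C; then aq. NaOAc, rt
Reagents that add atoms: none
Why: Friedel–Crafts C-acylation by the BF3-activated carboxylic acid at one of the two equivalent free ring carbons should give a single monoketone, because the first acyl group deactivates the ring toward a second.

**Step 2**
Reactants: 3 1-(2,4,6-trihydroxy-3-methylphenyl)-3-phenylpropan-1-one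
Product: 4 1-{4-[(tert-butyldimethylsilyl)oxy]-2,6-dihydroxy-3-methylphenyl}-3-phenylpropan-1-one
Conditions: TBSCl (1.05 equiv), imidazole (2.2 equiv), DMF–CH2Cl2, −20 → 0 °C
Reagents that add atoms: tert-butyldimethylsilyl chloride, CC(C)(C)[Si](C)(C)Cl
Why: Site-selective O-silylation should occur at the 4'-OH, which is para to the ketone, the most acidic phenol and the only one that neither flanks nor hydrogen-bonds to the carbonyl group.

**Step 3**
Reactants: 4 1-{4-[(tert-butyldimethylsilyl)oxy]-2,6-dihydroxy-3-methylphenyl}-3-phenylpropan-1-one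
Product: 6 2-[(tert-butyldimethylsilyl)oxy]-4,6-dihydroxy-3-methyl-5-(3-phenylpropanoyl)benzaldehyde, via methoxycarbenium triflate 5 (not isolated)
Conditions: Cl2CHOMe (2 equiv), AgOTf (3 equiv), CH2Cl2, −78 °C; then sat. aq. NaHCO3, 0 °C
Reagents that add atoms: dichloromethyl methyl ether, COC(Cl)Cl; water, O
Why: Rieche formylation in its silver triflate-promoted low-temperature form should substitute C5', the only unsubstituted ring A carbon (ortho/para to three oxygens), under conditions mild enough to spare the aryl silyl ether and the enolisable ketone.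

**Step 4**
Reactants: 6 2-[(tert-butyldimethylsilyl)oxy]-4,6-dihydroxy-3-methyl-5-(3-phenylpropanoyl)benzaldehyde; 7 isobutene (2-methylpropene)
Product: 9 1-{(4R)-5-[(tert-butyldimethylsilyl)oxy]-4,7-dihydroxy-2,2,6-trimethyl-3,4-dihydro-2H-chromen-8-yl}-3-phenylpropan-1-one, via tertiary carbocation 8 (not isolated)
Conditions: (S,S)-IDPi acid HN[P(=NSO2CF3)(O2Ar*)]2 with O2Ar* = (S)-3,3'-bis[3,5-bis(trifluoromethyl)phenyl]-1,1'-bi-2-naphtholate (5 mol %), isobutene (10 equiv, condensed in), CHCl3, 5 Å MS, −40 → −20 °C, sealed tube; Et3N quench at −40 °C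
Reagents that add atoms: none
Why: Proposed new method: the chiral acid protonates the formyl oxygen of 6 while one of its basic sulfonyl oxygens hydrogen-bonds the ortho 6'-OH, so that the resulting hydroxycarbenium, a protonated ortho-quinone methide (1-oxadiene O1''–C6'=C5'–C4''=OH+), is attacked on its Re face by the CH2 terminus of isobutene (Prins addition, C4''–C5'' bond) to give tertiary cation 8 inside the chiral ion pair, which the same phenol oxygen then captures at the CMe2 carbon (O1''–C6'' bond). The closest known reaction types are the chiral imidodiphosphate- and IDPi-catalysed asymmetric Prins cyclisations of salicylaldehydes, the IDPi-catalysed [4+2] cycloadditions of aldehydes with simple dienes, the chiral N-triflylphosphoramide-catalysed cycloadditions of ortho-quinone methides with unactivated 1,1-disubstituted alkenes, and the Lewis acid-mediated annulations of salicylaldehydes, orthoformates and alkenes to 4-alkoxychromans. Ring C closes as a six-membered ring in an asynchronous, stepwise oxa-[4+2] mode (intermolecular C–C bond first, then intramolecular six-membered O-capture of the cation), and the 1,1-disubstitution of isobutene fixes the orientation CH2 to carbon and CMe2 to oxygen. The only new stereocentre, C4'', is set under catalyst control: the acid enantiomer that shields the Si face is used ((S,S) is the working choice, its antipode otherwise), so that Re-face attack gives 4''R. Site selectivity is secured by the substrate, since the other ortho-hydroxyl (4'-O) is silylated and the 2'-OH is para to the formyl group and held on the ketone carbonyl by hydrogen bonding, which also leaves the 6'-OH free to chelate the aldehyde. Low temperature, the basic quench and the electron-withdrawing 1'-acyl group are relied on to keep the product carbinol from ionising.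

**Step 5**
Reactants: 9 1-{(4R)-5-[(tert-butyldimethylsilyl)oxy]-4,7-dihydroxy-2,2,6-trimethyl-3,4-dihydro-2H-chromen-8-yl}-3-phenylpropan-1-one
Product: 10 1-[(4R)-4,5,7-trihydroxy-2,2,6-trimethyl-3,4-dihydro-2H-chromen-8-yl]-3-phenylpropan-1-one, i.e. (4''R)-2',4',4''-trihydroxy-3',6'',6''-trimethylpyrano[2'',3'':6',5']dihydrochalcone
Conditions: Bu4NF (1.1 equiv), AcOH (1.1 equiv), THF, 0 °C
Reagents that add atoms: none
Why: Fluoride-mediated cleavage of the aryl silyl ether, buffered with acetic acid so that no free phenoxide can expel the benzylic hydroxyl, should leave the C4'' stereocentre and the ketone untouched.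

**Compound list**

1 | 2,4,6-trihydroxytoluene | Cc1c(O)cc(O)cc1O | starting material
2 | 3-phenylpropanoic acid | O=C(O)CCc1ccccc1 | starting material
3 | 1-(2,4,6-trihydroxy-3-methylphenyl)-3-phenylpropan-1-one | Cc1c(O)cc(O)c(C(=O)CCc2ccccc2)c1O | intermediate
4 | 1-{4-[(tert-butyldimethylsilyl)oxy]-2,6-dihydroxy-3-methylphenyl}-3-phenylpropan-1-one | Cc1c(O)c(C(=O)CCc2ccccc2)c(O)cc1O[Si](C)(C)C(C)(C)C | intermediate
5 | methoxycarbenium triflate of ring A at C5' (aryl–CH=O+Me, triflate counter-ion; not isolated) | Cc1c(O)c(C(=O)CCc2ccccc2)c(O)c(C=[O+]C)c1O[Si](C)(C)C(C)(C)C.[O-]S(=O)(=O)C(F)(F)F | intermediate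
6 | 2-[(tert-butyldimethylsilyl)oxy]-4,6-dihydroxy-3-methyl-5-(3-phenylpropanoyl)benzaldehyde | Cc1c(O)c(C(=O)CCc2ccccc2)c(O)c(C=O)c1O[Si](C)(C)C(C)(C)C | intermediate
7 | isobutene (2-methylpropene) | CC(C)=C | starting material
8 | (R)-configured tertiary carbocation from Prins addition of isobutene to 6 (ion-paired with the catalyst anion; not isolated) | Cc1c(O)c(C(=O)CCc2ccccc2)c(O)c([C@H](O)C[C+](C)C)c1O[Si](C)(C)C(C)(C)C | intermediate
9 | 1-{(4R)-5-[(tert-butyldimethylsilyl)oxy]-4,7-dihydroxy-2,2,6-trimethyl-3,4-dihydro-2H-chromen-8-yl}-3-phenylpropan-1-one | Cc1c(O)c(C(=O)CCc2ccccc2)c2c(c1O[Si](C)(C)C(C)(C)C)[C@H](O)CC(C)(C)O2 | intermediate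
10 | 1-[(4R)-4,5,7-trihydroxy-2,2,6-trimethyl-3,4-dihydro-2H-chromen-8-yl]-3-phenylpropan-1-one | Cc1c(O)c(C(=O)CCc2ccccc2)c2c(c1O)[C@H](O)CC(C)(C)O2 | target

**Step count and risks**

Total steps: 5. Longest linear sequence: 5 steps (1 → 3 → 4 → 6 → 9 → 10).

Steps most likely to fail:

1. Step 4 (Proposed new method). What may go wrong:
   - too little electrophilic activation of the very electron-rich, hexasubstituted aldehyde toward a weakly nucleophilic alkene;
   - poor enantiofacial discrimination of so crowded a substrate in the catalyst pocket;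
   - acid-promoted ionisation of the product carbinol (dehydration toward the 2H-chromene or racemisation);
   - acid-initiated oligomerisation of isobutene.

   The fallback uses known chemistry and splits the annulation into two operations. It sets out from 6. A chiral phosphoric acid-catalysed asymmetric allylboration with 2-methylallylboronic acid pinacol ester is run with (R)-3,3'-bis(2,4,6-triisopropylphenyl)-1,1'-binaphthyl-2,2'-diyl hydrogen phosphate in toluene at −30 °C, the catalyst antipode being chosen for Re-face delivery. It should give the homoallylic alcohol 1-{4-[(tert-butyldimethylsilyl)oxy]-2,6-dihydroxy-3-[(1R)-1-hydroxy-3-methylbut-3-en-1-yl]-5-methylphenyl}-3-phenylpropan-1-one F1. Its 1,1-disubstituted alkene is then closed onto the 6'-OH by a Mukaiyama-type hydrogen-atom-transfer hydroalkoxylation (Markovnikov, neutral conditions): [N,N'-bis(3,5-di-tert-butylsalicylidene)-1,2-cyclohexanediaminato]cobalt (divalent cobalt), N-fluoro-2,4,6-trimethylpyridinium triflate, PhSiH3, PhCF3, rt. This comes back to the route at 9.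

2. Step 3. What may go wrong: loss of the aryl silyl ether to the triflic acid set free, or attack of the electrophile at a phenol oxygen or at the enolisable ketone α-carbon instead of C5'. The fallback sets out from 4 and uses a base-mediated, phenoxide-directed ortho-formylation (Casnati–Skattebøl: MgCl2, Et3N, paraformaldehyde, THF, reflux). The magnesium 6'-phenoxide should deliver formaldehyde to C5' to give the salicyl alcohol 1-{4-[(tert-butyldimethylsilyl)oxy]-2,6-dihydroxy-3-(hydroxymethyl)-5-methylphenyl}-3-phenylpropan-1-one F2. A second equivalent of formaldehyde oxidises this in the same flask by Oppenauer-type hydride transfer, which comes back to the route at 6.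

3. Step 2. What may go wrong: poor site selectivity among the three phenols, or over-silylation. The fallback sets out from 3 and inverts the order, so that selectivity rests on a different principle.
   - Rieche formylation of unprotected 3 (Cl2CHOMe, TiCl4, CH2Cl2, 0 °C) should give 2,4,6-trihydroxy-3-methyl-5-(3-phenylpropanoyl)benzaldehyde F3.
   - Silylation with two equivalents of TBSCl/imidazole should spare only the hydroxyl flanked by, and hydrogen-bonded between, both carbonyl groups, giving 2,4-bis[(tert-butyldimethylsilyl)oxy]-6-hydroxy-3-methyl-5-(3-phenylpropanoyl)benzaldehyde F4.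
   - Annulation with isobutene under the conditions of step 4 should give 1-{(4R)-5,7-bis[(tert-butyldimethylsilyl)oxy]-4-hydroxy-2,2,6-trimethyl-3,4-dihydro-2H-chromen-8-yl}-3-phenylpropan-1-one F5.
   - Double desilylation (Bu4NF/AcOH, THF, 0 °C) comes back to the route at 10.

**Further compounds**

F1 | step 4 | 1-{4-[(tert-butyldimethylsilyl)oxy]-2,6-dihydroxy-3-[(1R)-1-hydroxy-3-methylbut-3-en-1-yl]-5-methylphenyl}-3-phenylpropan-1-one | Cc1c(O)c(C(=O)CCc2ccccc2)c(O)c([C@H](O)CC(C)=C)c1O[Si](C)(C)C(C)(C)C
F2 | step 3 | 1-{4-[(tert-butyldimethylsilyl)oxy]-2,6-dihydroxy-3-(hydroxymethyl)-5-methylphenyl}-3-phenylpropan-1-one | Cc1c(O)c(C(=O)CCc2ccccc2)c(O)c(CO)c1O[Si](C)(C)C(C)(C)C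
F3 | step 2 | 2,4,6-trihydroxy-3-methyl-5-(3-phenylpropanoyl)benzaldehyde | Cc1c(O)c(C(=O)CCc2ccccc2)c(O)c(C=O)c1O
F4 | step 2 | 2,4-bis[(tert-butyldimethylsilyl)oxy]-6-hydroxy-3-methyl-5-(3-phenylpropanoyl)benzaldehyde | Cc1c(O[Si](C)(C)C(C)(C)C)c(C(=O)CCc2ccccc2)c(O)c(C=O)c1O[Si](C)(C)C(C)(C)C
F5 | step 2 | 1-{(4R)-5,7-bis[(tert-butyldimethylsilyl)oxy]-4-hydroxy-2,2,6-trimethyl-3,4-dihydro-2H-chromen-8-yl}-3-phenylpropan-1-one | Cc1c(O[Si](C)(C)C(C)(C)C)c(C(=O)CCc2ccccc2)c2c(c1O[Si](C)(C)C(C)(C)C)[C@H](O)CC(C)(C)O2
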